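The route rests on cutting the bond between C1 of ring A (the 4-hydroxy-3-methoxyphenyl ring) and the ketone carbon C7. A base-free Liebeskind–Srogl coupling of an unprotected arylboronic acid with a lactone thioester makes this bond in the last step and gives the free phenol target directly. It exploits the malonyl array C7–C8–C9. Only the C7(=O)–S bond adds to palladium, the lactone C9(=O)–O bond does not, and the acidic C8–H is left alone. The thioester derives from a cyclopropane-fused lactone built from (R)-epichlorohydrin. Its C8–C7' bond, absent from the target, carries the chirality to C8' and is cleaved by the ring B cuprate.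

Key step: step 4

Remark: lignan numbering is used (ring A = C1–C6, C7 = ketone carbon, C8 = lactone α-carbon, C9 = lactone carbonyl, ring B = C1'–C6' of the 3,4-dimethoxyphenyl ring, C7' = benzylic CH2, C8' = lactone β-carbon, C9' = OCH2). C8 lies between two carbonyl groups and is assumed to equilibrate to the trans isomer drawn, so only C8' has to be set irreversibly.

Step 1
Reactants: 1 (R)-epichlorohydrin; 2 di-tert-butyl malonate
Product: 4 tert-butyl (1R,5R)-2-oxo-3-oxabicyclo[3.1.0]hexane-1-carboxylate, via epoxymalonate 3 (not isolated)
Conditions: KOtBu (1.2 equiv), tBuOH, 25 → 70 °C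
Reagents that add atoms: none
Why: In this known malonate cyclopropanation-lactonisation cascade the enolate opens the epoxide at its CH2 terminus, the alkoxide displaces chloride to give 3, the malonate carbon opens the new epoxide 3-exo-tet with inversion and the cis alkoxide lactonises, so C8' (C5 of the bicycle) comes from the chiral pool through one inversion and C8 (C1) is fixed by the obligatory cis ring fusion.

Step 2
Reactants: 4 tert-butyl (1R,5R)-2-oxo-3-oxabicyclo[3.1.0]hexane-1-carboxylate; 5 4-bromo-1,2-dimethoxybenzene
Product: 7 tert-butyl (3R,4R)-4-(3,4-dimethoxybenzyl)-2-oxotetrahydrofuran-3-carboxylate, via arylmagnesium bromide 6 (not isolated)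
Conditions: 5, Mg, THF, 40 °C; then CuBr·SMe2 (20 mol %), −40 °C, add 4, −40 → −20 °C; cold 1 M HCl
Reagents that add atoms: none
Why: In this copper-catalysed homoconjugate addition of an aryl Grignard reagent to a doubly activated cyclopropane the arylcopper species attacks the unsubstituted carbon C7' in SN2 fashion and cleaves the temporary C8–C7' bond to a malonate-type enolate, so C8' keeps the configuration of 4, the bulky ester and low temperature hold back carbonyl addition, and protonation with equilibration places the ester at C8 trans to the new benzyl group.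

Step 3
Reactants: 7 tert-butyl (3R,4R)-4-(3,4-dimethoxybenzyl)-2-oxotetrahydrofuran-3-carboxylate
Product: 9 S-phenyl (3R,4R)-4-(3,4-dimethoxybenzyl)-2-oxotetrahydrofuran-3-carbothioate, via lactone acid 8 (not isolated)
Conditions: TFA, Et3SiH, CH2Cl2, 0 → 20 °C; evaporate with toluene below 25 °C; then PhSH, DCC, DMAP (5 mol %), CH2Cl2, 0 °C
Reagents that add atoms: thiophenol, Sc1ccccc1
Why: Acidolysis of the tert-butyl ester with Et3SiH as cation trap (so that ring B is not tert-butylated) is followed by Steglich-type carbodiimide thioesterification of the crude malonic half-acid, which is kept cold to avoid decarboxylation, while C8' is not involved and the labile C8 stays trans.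

Step 4
Reactants: 9 S-phenyl (3R,4R)-4-(3,4-dimethoxybenzyl)-2-oxotetrahydrofuran-3-carbothioate; 10 (4-hydroxy-3-methoxyphenyl)boronic acid
Product: 11 (3S,4R)-4-(3,4-dimethoxybenzyl)-3-(4-hydroxy-3-methoxybenzoyl)dihydrofuran-2(3H)-one (CNP0296372.1)
Conditions: Pd2(dba)3 (2.5 mol %), P(2-furyl)3 (15 mol %), Cu(O2CC4H3S) (copper thiophene-2-carboxylate, 2 equiv), THF, 45 °C, Ar; wash with 0.5 M HCl
Reagents that add atoms: none
Why: This is a Liebeskind–Srogl ketone synthesis, a known palladium-catalysed, copper-carboxylate-mediated coupling of thioesters with boronic acids: zerovalent palladium inserts into the C7(=O)–S bond of 9, the monovalent copper takes the thiolate from divalent palladium while its carboxylate activates boron, the aryl group of 10 is handed over through its ipso carbon C1, and reductive elimination forms the C1–C7 bond. No ring is closed and no base is present, so the acidic C8–H, the free C4–OH of ring A and the retro-Claisen-prone β-keto lactone product should all survive, which makes phenol protection unnecessary. Site selectivity on ring A (para to OH, meta to OMe) is fixed by the position of boron, whereas an acylium ion or ketene at C7 (Friedel–Crafts or Fries logic) would be captured first by C6' of the electron-rich ring B in a six-membered ring closure. Chemoselectivity between the two carbonyl groups on C8 rests on the soft C–S bond, since the lactone C9(=O)–O bond and the aryl–O bonds do not add to palladium under these conditions. C8' is not touched, while C8 is stereolabile in 9 and in 11 and should settle through the enol to the trans (3S,4R) arrangement, with the C8' benzyl substituent as the controlling element. The step needs transmetalation to outrun loss of CO from the acylpalladium species, which the weakly donating P(2-furyl)3, the excess copper carboxylate and a temperature at or below 45 °C should secure.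

Compound list
1 | (R)-epichlorohydrin, (2R)-2-(chloromethyl)oxirane | ClC[C@H]1CO1 | starting material
2 | di-tert-butyl malonate | CC(C)(C)OC(=O)CC(=O)OC(C)(C)C | starting material
3 | di-tert-butyl 2-{[(2R)-oxiran-2-yl]methyl}malonate | CC(C)(C)OC(=O)C(C[C@@H]1CO1)C(=O)OC(C)(C)C | intermediate
4 | tert-butyl (1R,5R)-2-oxo-3-oxabicyclo[3.1.0]hexane-1-carboxylate | CC(C)(C)OC(=O)[C@]12C[C@H]1COC2=O | intermediate
5 | 4-bromo-1,2-dimethoxybenzene | COc1ccc(Br)cc1OC | starting material
6 | (3,4-dimethoxyphenyl)magnesium bromide | COc1ccc([Mg]Br)cc1OC | intermediate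
7 | tert-butyl (3R,4R)-4-(3,4-dimethoxybenzyl)-2-oxotetrahydrofuran-3-carboxylate (trans) | CC(C)(C)OC(=O)[C@H]1C(=O)OC[C@@H]1Cc1ccc(OC)c(OC)c1 | intermediate
8 | (3S,4R)-4-(3,4-dimethoxybenzyl)-2-oxotetrahydrofuran-3-carboxylic acid (trans) | OC(=O)[C@H]1C(=O)OC[C@@H]1Cc1ccc(OC)c(OC)c1 | intermediate
9 | S-phenyl (3R,4R)-4-(3,4-dimethoxybenzyl)-2-oxotetrahydrofuran-3-carbothioate (trans) | O=C(Sc1ccccc1)[C@H]1C(=O)OC[C@@H]1Cc1ccc(OC)c(OC)c1 | intermediate
10 | (4-hydroxy-3-methoxyphenyl)boronic acid | COc1cc(B(O)O)ccc1O | starting material
11 | (3S,4R)-4-(3,4-dimethoxybenzyl)-3-(4-hydroxy-3-methoxybenzoyl)dihydrofuran-2(3H)-one | COc1cc(C(=O)[C@H]2C(=O)OC[C@@H]2Cc2ccc(OC)c(OC)c2)ccc1O | target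

Total steps: 4. Longest linear sequence: 4 steps (1 → 4 → 7 → 9 → 11).

Steps most likely to fail

**Step 4.**
- Risks: The acylpalladium intermediate may lose CO, because a stabilised palladium enolate would result. The electron-rich boronic acid may protodeboronate. The enolisable dicarbonyl unit may tie up copper.
- Fallback: It carries out the acyl–aryl coupling on the bicycle, where C8 is quaternary and cannot enolise, and opens the cyclopropane afterwards. It sets out from 4.
  - TFA/Et3SiH should give (1S,5R)-2-oxo-3-oxabicyclo[3.1.0]hexane-1-carboxylic acid F1.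
  - PhSH/DCC should give S-phenyl (1R,5R)-2-oxo-3-oxabicyclo[3.1.0]hexane-1-carbothioate F2.
  - Liebeskind–Srogl coupling with commercial [4-(benzyloxy)-3-methoxyphenyl]boronic acid should give (1S,5R)-1-[4-(benzyloxy)-3-methoxybenzoyl]-3-oxabicyclo[3.1.0]hexan-2-one F3.
  - Reagent 6 with a full equivalent of CuBr·SMe2 at −78 → −40 °C should open the cyclopropane, now activated by ketone and lactone, at C7'. This gives (3S,4R)-3-[4-(benzyloxy)-3-methoxybenzoyl]-4-(3,4-dimethoxybenzyl)dihydrofuran-2(3H)-one F4.
  - Hydrogenolysis (H2, Pd/C, EtOAc) comes back to the route at 11.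

**Step 3.**
- Risks: The malonic half-acid may decarboxylate on concentration. The tert-butyl cation may be captured by ring B. Carbodiimide activation may lead to self-condensation through an acylketene.
- Fallback: It gives up C7 deliberately and puts it back already as the thioester. It sets out from 7.
  - TFA/Et3SiH leads to 8, and heating crude 8 in toluene at 110 °C should give (4R)-4-(3,4-dimethoxybenzyl)dihydrofuran-2(3H)-one F5.
  - Enolisation with LiN(SiMe3)2 (2.2 equiv, THF, −78 °C) and C-acylation with commercial S-phenyl chlorothioformate comes back to the route at 9. The trans arrangement is again reached by equilibration.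

**Step 1.**
- Risks: Enantiopurity may leak through competing direct displacement of chloride, a pathway that leads to the mirror-image bicycle. Lactonisation onto the hindered tert-butyl ester may be slow.
- Fallback: It changes the electrophile and the order of bond formation. It sets out from 2, which is deprotonated (NaH, THF/DMF) and alkylated with commercial (S)-glycidyl 3-nitrobenzenesulfonate.
  - The sulfonate is displaced first and the original epoxide is kept, so the same epoxymalonate 3 should form by a single pathway.
  - Compound 3 then closes to the cyclopropane and lactonises, and the fallback comes back to the route at 4.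

Further compounds
F1 | step 4 | (1S,5R)-2-oxo-3-oxabicyclo[3.1.0]hexane-1-carboxylic acid | OC(=O)[C@]12C[C@H]1COC2=O
F2 | step 4 | S-phenyl (1R,5R)-2-oxo-3-oxabicyclo[3.1.0]hexane-1-carbothioate | O=C(Sc1ccccc1)[C@]12C[C@H]1COC2=O
F3 | step 4 | (1S,5R)-1-[4-(benzyloxy)-3-methoxybenzoyl]-3-oxabicyclo[3.1.0]hexan-2-one | COc1cc(C(=O)[C@]23C[C@H]2COC3=O)ccc1OCc1ccccc1
F4 | step 4 | (3S,4R)-3-[4-(benzyloxy)-3-methoxybenzoyl]-4-(3,4-dimethoxybenzyl)dihydrofuran-2(3H)-one | COc1cc(C(=O)[C@H]2C(=O)OC[C@@H]2Cc2ccc(OC)c(OC)c2)ccc1OCc1ccccc1
F5 | step 3 | (4R)-4-(3,4-dimethoxybenzyl)dihydrofuran-2(3H)-one | COc1ccc(C[C@H]2COC(=O)C2)cc1OC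
F0 | step 1 | none | none
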